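**Plan**
- Cuts, in retrosynthetic order: the nine O-benzyl groups; C3–OH and C4–H of the upper pyran ring (back to a C3=C4 alkene, a 4-aryl-flav-3-ene); the O1–C2 bond of that ring (back to an acyclic 1,1,3-triaryl allylic carbinol); the interflavanoid C4–C8 bond (chalcone ketone plus 8-lithiated catechin); the chalcone Cα=Cβ bond (aldol).
- Forward: rings D, E and F (lower benzo, catechol and pyran rings) come intact from (+)-catechin; rings A and B (upper 7,8-dioxygenated benzo ring and catechol) are joined as a chalcone; aryllithium addition unites the halves at C4–C8; ring C (upper pyran) closes last through O1–C2; the alkene is then hydrated.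
- Enabling feature: in the upper unit the phenolic O1 on C8a is ortho to C4, C4 carries two electron-rich aryl rings (A and D), and C2 is benzylic to ring B with its 4'-oxygen para. C2–C3–C4 can therefore be raised to a stabilised allyl cation (a protonated vinylogous ortho-quinone methide) that O1 can close only at C2. The extra unsaturation at C3=C4 is the helper and is removed by hydroboration.
- Stereochemistry: lower C2 and C3 from (+)-catechin; upper C2 from a chiral N-triflylphosphoramide in the ring closure; upper C3 and C4 from syn hydroboration anti to the 2-aryl group.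

Key step: step 9

The catalyst enantiomer that gives the (2S)-chromene is chosen by testing the sense of induction on this substrate in a small-scale trial.

Step 1
Reactants: 1 (+)-catechin
Product: 2 5,7,3',4'-tetra-O-benzyl-(+)-catechin
Conditions: BnBr (4.4 equiv), K2CO3, DMF, 0 °C to rt
Reagents that add atoms: benzyl bromide, BrCc1ccccc1
Why: Williamson etherification of the four phenols with a weak base should leave the secondary 3-OH free and avoid the strong-base opening of ring F that epimerises C2; no stereocentre is touched.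

Step 2
Reactants: 2 5,7,3',4'-tetra-O-benzyl-(+)-catechin
Product: 3 3,5,7,3',4'-penta-O-benzyl-(+)-catechin
Conditions: NaH, BnBr, DMF, 0 °C to rt
Reagents that add atoms: benzyl bromide, BrCc1ccccc1
Why: Williamson etherification of the remaining secondary alcohol through its sodium alkoxide is safe now that no free phenol is left to trigger C2 epimerisation.

Step 3
Reactants: 3 3,5,7,3',4'-penta-O-benzyl-(+)-catechin
Product: 4 8-bromo-3,5,7,3',4'-penta-O-benzyl-(+)-catechin
Conditions: NBS (1.0 equiv), CH2Cl2, −78 °C to 0 °C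
Reagents that add atoms: N-bromosuccinimide, O=C1CCC(=O)N1Br
Why: Electrophilic aromatic bromination of the phloroglucinol-type ring D of 5,7-di-O-benzyl flavan-3-ol ethers is known to occur selectively at C8, the position between the ring oxygen and the 7-benzyloxy group.

Step 4
Reactants: 5 1-(2,3,4-trihydroxyphenyl)ethanone (gallacetophenone)
Product: 6 1-[3,4-bis(benzyloxy)-2-hydroxyphenyl]ethanone
Conditions: BnBr (2.1 equiv), K2CO3, acetone, reflux
Reagents that add atoms: benzyl bromide, BrCc1ccccc1
Why: Williamson etherification in which the 2-OH, hydrogen-bonded to the acetyl carbonyl, is the least nucleophilic phenol and should stay free.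

Step 5
Reactants: 6 1-[3,4-bis(benzyloxy)-2-hydroxyphenyl]ethanone; 7 3,4-bis(benzyloxy)benzaldehyde
Product: 8 (E)-2'-hydroxy-3,4,3',4'-tetrakis(benzyloxy)chalcone
Conditions: KOH (50% aq.), EtOH/THF, rt; then cold dilute HCl
Reagents that add atoms: none
Why: Claisen–Schmidt aldol condensation, in which dehydration under thermodynamic control gives the E enone.

Step 6
Reactants: 8 (E)-2'-hydroxy-3,4,3',4'-tetrakis(benzyloxy)chalcone
Product: 9 2'-O-tert-butyldimethylsilyl ether of chalcone 8
Conditions: TBSOTf, 2,6-lutidine, CH2Cl2, 0 °C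
Reagents that add atoms: tert-butyldimethylsilyl triflate, CC(C)(C)[Si](C)(C)OS(=O)(=O)C(F)(F)F
Why: Silylation of the chelated phenol with the reactive silyl triflate masks the acidic OH (which would quench the aryllithium and deactivate the ketone as its phenoxide) with a group that fluoride removes without acid.

Step 7
Reactants: 4 8-bromo-3,5,7,3',4'-penta-O-benzyl-(+)-catechin; 9 2'-O-TBS chalcone
Product: 11 silyl-protected triaryl allylic carbinol (both epimers at the carbinol carbon), via 8-lithio-penta-O-benzylcatechin 10 (not isolated)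
Conditions: t-BuLi (2.0 equiv), THF, −78 °C; then 9 in THF, −78 °C; H2O quench at −78 °C
Reagents that add atoms: none
Why: Bromine–lithium exchange followed by 1,2-addition of the hard aryllithium to the enone carbonyl at low temperature fixes the C4–C8 bond with complete 8-regiochemistry; the carbinol stereocentre forms unselectively and is erased in step 9, and the cold quench suppresses O-to-O silyl migration.

Step 8
Reactants: 11 silyl-protected triaryl allylic carbinol
Product: 12 phenolic triaryl allylic carbinol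
Conditions: TBAF, AcOH (1:1), THF, 0 °C; NaHCO3 work-up, filtration through Et3N-deactivated silica, used at once
Reagents that add atoms: none
Why: Fluoride cleavage of the aryl silyl ether under buffered, non-ionising conditions should free the ring A phenol while the acid-labile tertiary allylic alcohol survives.

Step 9
Reactants: 12 phenolic triaryl allylic carbinol
Product: 14 (2S)-4-aryl-2H-chromene (benzylated 4-(catechin-8-yl)flav-3-ene), via triarylallyl cation 13 (not isolated)
Conditions: 3,3'-bis(2,4,6-triisopropylphenyl)-1,1'-binaphthyl-2,2'-diyl N-(trifluoromethylsulfonyl)phosphoramide (10 mol %, the antipode that furnishes the (2S)-chromene), toluene, −78 °C; Et3N quench at −78 °C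
Reagents that add atoms: none
Why: The N-triflylphosphoramide protonates the tertiary bis-benzylic allylic hydroxyl of 12, water leaves, and the 1,1,3-triarylallyl cation 13 (charge shared between C4 with rings A and D and C2 with the para-oxygenated ring B) stays paired with the chiral phosphoramide anion while the ring A 8a-OH, hydrogen-bonded to that anion, attacks the C2 terminus. The closest known reaction type is the chiral Brønsted acid (contact ion pair) catalysed intramolecular allylic substitution of 2-(1-hydroxyallyl)phenols to 2-aryl-2H-chromenes, which can also be read as the oxa-6π closure of a protonated vinylogous ortho-quinone methide. Ring C closes in the 6-endo-trig mode (O1 onto C2, the C3=C4 bond ending inside the ring); attack at C4 would give a four-membered ring, so the regiochemistry is fixed. The only new stereocentre, C2, is controlled by the chiral anion, which shields one face of the planar C2 terminus; the carbinol stereocentre of 12 is lost in the cation, so both epimers converge, and the geometric isomers of 13 about C3–C4 interconvert so that only the one with the phenol syn to C2 closes. The step needs face selectivity at C2 against the remote stereocentres of the catechin unit (catalyst control, with the two C2 epimers being separable diastereomers) and kinetic control, which the low temperature and the cold amine quench should secure by stopping the electron-rich chromene from reionising.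

Step 10
Reactants: 14 (2S)-4-aryl-2H-chromene
Product: 16 nona-O-benzyl mesquitol-(4α→8)-catechin, via C3 alkylborane 15 (not isolated)
Conditions: BH3·THF, THF, 0 °C to rt; then NaOH, H2O2, 0 °C to rt
Reagents that add atoms: hydrogen peroxide, OO
Why: Hydroboration–oxidation of the styrenic C3=C4 bond, as known for flav-3-enes, puts boron on the non-benzylic C3 and hydrogen on C4 in a syn fashion from the face opposite the 2-aryl group, and oxidation with retention should give the 2,3-trans-3,4-trans (2R,3S,4S) array.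

Step 11
Reactants: 16 nona-O-benzyl mesquitol-(4α→8)-catechin
Product: 17 mesquitol-(4α→8)-catechin (target, CNP0231186.1)
Conditions: H2 (1 atm), Pd(OH)2/C, THF/MeOH/H2O, rt
Reagents that add atoms: none
Why: Hydrogenolysis of the eight aryl and one alkyl benzyl ethers under conditions standard for benzylated proanthocyanidins should leave the flavan C2–O1 bonds and the C4–C8 bond intact and touch no stereocentre.

**Compound list**
1 | (+)-catechin, (2R,3S) | O[C@H]1Cc2c(O)cc(O)cc2O[C@@H]1c1ccc(O)c(O)c1 | starting material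
2 | 5,7,3',4'-tetra-O-benzyl-(+)-catechin | O[C@H]1Cc2c(OCc3ccccc3)cc(OCc3ccccc3)cc2O[C@@H]1c1ccc(OCc2ccccc2)c(OCc2ccccc2)c1 | intermediate
3 | 3,5,7,3',4'-penta-O-benzyl-(+)-catechin | C(c1ccccc1)O[C@H]1Cc2c(OCc3ccccc3)cc(OCc3ccccc3)cc2O[C@@H]1c1ccc(OCc2ccccc2)c(OCc2ccccc2)c1 | intermediate
4 | 8-bromo-3,5,7,3',4'-penta-O-benzyl-(+)-catechin | C(c1ccccc1)O[C@H]1Cc2c(OCc3ccccc3)cc(OCc3ccccc3)c(Br)c2O[C@@H]1c1ccc(OCc2ccccc2)c(OCc2ccccc2)c1 | intermediate
5 | 1-(2,3,4-trihydroxyphenyl)ethanone (gallacetophenone) | CC(=O)c1ccc(O)c(O)c1O | starting material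
6 | 1-[3,4-bis(benzyloxy)-2-hydroxyphenyl]ethanone | CC(=O)c1ccc(OCc2ccccc2)c(OCc2ccccc2)c1O | intermediate
7 | 3,4-bis(benzyloxy)benzaldehyde | O=Cc1ccc(OCc2ccccc2)c(OCc2ccccc2)c1 | starting material
8 | (E)-1-[3,4-bis(benzyloxy)-2-hydroxyphenyl]-3-[3,4-bis(benzyloxy)phenyl]prop-2-en-1-one | O=C(/C=C/c1ccc(OCc2ccccc2)c(OCc2ccccc2)c1)c1ccc(OCc2ccccc2)c(OCc2ccccc2)c1O | intermediate
9 | (E)-1-[3,4-bis(benzyloxy)-2-(tert-butyldimethylsilyloxy)phenyl]-3-[3,4-bis(benzyloxy)phenyl]prop-2-en-1-one | O=C(/C=C/c1ccc(OCc2ccccc2)c(OCc2ccccc2)c1)c1ccc(OCc2ccccc2)c(OCc2ccccc2)c1O[Si](C)(C)C(C)(C)C | intermediate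
10 | 8-lithio-3,5,7,3',4'-penta-O-benzyl-(+)-catechin | C(c1ccccc1)O[C@H]1Cc2c(OCc3ccccc3)cc(OCc3ccccc3)c([Li])c2O[C@@H]1c1ccc(OCc2ccccc2)c(OCc2ccccc2)c1 | intermediate (not isolated)
11 | (E)-1-[3,4-bis(benzyloxy)-2-(tert-butyldimethylsilyloxy)phenyl]-3-[3,4-bis(benzyloxy)phenyl]-1-[(2R,3S)-penta-O-benzylcatechin-8-yl]prop-2-en-1-ol, both epimers at C1 | OC(/C=C/c1ccc(OCc2ccccc2)c(OCc2ccccc2)c1)(c1ccc(OCc2ccccc2)c(OCc2ccccc2)c1O[Si](C)(C)C(C)(C)C)c1c(OCc2ccccc2)cc(OCc2ccccc2)c2c1O[C@H](c1ccc(OCc3ccccc3)c(OCc3ccccc3)c1)[C@@H](OCc1ccccc1)C2 | intermediate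
12 | (E)-1-[3,4-bis(benzyloxy)-2-hydroxyphenyl]-3-[3,4-bis(benzyloxy)phenyl]-1-[(2R,3S)-penta-O-benzylcatechin-8-yl]prop-2-en-1-ol, both epimers at C1 | OC(/C=C/c1ccc(OCc2ccccc2)c(OCc2ccccc2)c1)(c1ccc(OCc2ccccc2)c(OCc2ccccc2)c1O)c1c(OCc2ccccc2)cc(OCc2ccccc2)c2c1O[C@H](c1ccc(OCc3ccccc3)c(OCc3ccccc3)c1)[C@@H](OCc1ccccc1)C2 | intermediate
13 | 1,1,3-triarylallyl cation (protonated vinylogous ortho-quinone methide), drawn with the charge at C2 and the phenol syn to C2, paired with the phosphoramide anion | Oc1c(OCc2ccccc2)c(OCc2ccccc2)ccc1/C(=C\[CH+]c1ccc(OCc2ccccc2)c(OCc2ccccc2)c1)c1c(OCc2ccccc2)cc(OCc2ccccc2)c2c1O[C@H](c1ccc(OCc3ccccc3)c(OCc3ccccc3)c1)[C@@H](OCc1ccccc1)C2 | intermediate (not isolated)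
14 | (2S)-7,8-bis(benzyloxy)-2-[3,4-bis(benzyloxy)phenyl]-4-[(2R,3S)-penta-O-benzylcatechin-8-yl]-2H-chromene | C(c1ccccc1)Oc1ccc([C@H]2Oc3c(ccc(OCc4ccccc4)c3OCc3ccccc3)C(=C2)c2c(OCc3ccccc3)cc(OCc3ccccc3)c3c2O[C@H](c2ccc(OCc4ccccc4)c(OCc4ccccc4)c2)[C@@H](OCc2ccccc2)C3)cc1OCc1ccccc1 | intermediate
15 | C3 monoalkylborane of 14 (boron on C3 and hydrogen on C4, both anti to the 2-aryl group) | C(c1ccccc1)Oc1ccc([C@H]2Oc3c(ccc(OCc4ccccc4)c3OCc3ccccc3)[C@@H](c3c(OCc4ccccc4)cc(OCc4ccccc4)c4c3O[C@H](c3ccc(OCc5ccccc5)c(OCc5ccccc5)c3)[C@@H](OCc3ccccc3)C4)[C@@H]2B)cc1OCc1ccccc1 | intermediate (not isolated)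
16 | (2R,3S,4S)-7,8-bis(benzyloxy)-2-[3,4-bis(benzyloxy)phenyl]-4-[(2R,3S)-penta-O-benzylcatechin-8-yl]chroman-3-ol | C(c1ccccc1)Oc1ccc([C@H]2Oc3c(ccc(OCc4ccccc4)c3OCc3ccccc3)[C@@H](c3c(OCc4ccccc4)cc(OCc4ccccc4)c4c3O[C@H](c3ccc(OCc5ccccc5)c(OCc5ccccc5)c3)[C@@H](OCc3ccccc3)C4)[C@@H]2O)cc1OCc1ccccc1 | intermediate
17 | (2R,3S,4S)-2-(3,4-dihydroxyphenyl)-4-[(2R,3S)-2-(3,4-dihydroxyphenyl)-3,5,7-trihydroxychroman-8-yl]chroman-3,7,8-triol, mesquitol-(4α→8)-catechin | Oc1ccc([C@H]2Oc3c(ccc(O)c3O)[C@@H](c3c(O)cc(O)c4c3O[C@H](c3ccc(O)c(O)c3)[C@@H](O)C4)[C@@H]2O)cc1O | target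

**Step count**
Total: 11 steps. Longest linear sequence: 8 steps (steps 1, 2, 3, 7, 8, 9, 10, 11 from (+)-catechin; the chalcone branch, steps 4, 5, 6 and then 7 to 11, is equally long).

**Steps most likely to fail**

Step 9. The chiral anion may lose control of the C2 face against the chiral lower unit. The very electron-rich chromene may also reionise under the acid, which would erode C2. Fallback from 12 back to 14: cyclise 12 with an achiral acid (pyridinium p-toluenesulfonate, CH2Cl2, 0 °C). This should give 14 together with its C2 epimer, the (2R)-chromene F1; the two are diastereomers because of the (2R,3S) lower unit and should be separable by chromatography or preparative HPLC. F1 is resubmitted to the same acid, which reopens C2–O1 through cation 13 and restores the mixture, so material is funnelled to 14 over a few cycles.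

Step 10. Hydroboration of the hindered trisubstituted alkene, flanked by the di-ortho-substituted ring D, may be slow or poorly face-selective, and borane may open the chromene as a Lewis acid.

Step 7. The di-ortho-substituted aryllithium may add in conjugate fashion, enolise nothing useful or simply not attack the hindered ketone, and the silyl group may migrate. Fallback from 8 and 3 back to 16, in which the C4–C8 bond is made by Friedel–Crafts arylation:
- Luche reduction of 8 (NaBH4, CeCl3·7H2O, MeOH/THF, 0 °C) should give the racemic allylic alcohol F2.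
- The chiral N-triflylphosphoramide of step 9 (in the enantiomeric series that gives 2S on this substrate; toluene, −78 °C) should cyclise F2 to the (2S)-flav-3-ene F3.
- OsO4 (cat.), N-methylmorpholine N-oxide, acetone/H2O should dihydroxylate F3 anti to the 2-aryl group to the 2,3-trans-3,4-cis-flavan-3,4-diol F4.
- TMSOTf (CH2Cl2, −78 °C) ionises C4 of F4 in the presence of excess 3, whose C8 should attack the C4 cation anti to the 3-OH and give 16 (3,4-trans).

Further compounds
F1 | step 9 | (2R)-7,8-bis(benzyloxy)-2-[3,4-bis(benzyloxy)phenyl]-4-[(2R,3S)-penta-O-benzylcatechin-8-yl]-2H-chromene (C2 epimer of 14) | C(c1ccccc1)Oc1ccc([C@@H]2Oc3c(ccc(OCc4ccccc4)c3OCc3ccccc3)C(=C2)c2c(OCc3ccccc3)cc(OCc3ccccc3)c3c2O[C@H](c2ccc(OCc4ccccc4)c(OCc4ccccc4)c2)[C@@H](OCc2ccccc2)C3)cc1OCc1ccccc1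
F2 | step 7 | (E)-1-[3,4-bis(benzyloxy)-2-hydroxyphenyl]-3-[3,4-bis(benzyloxy)phenyl]prop-2-en-1-ol, racemic | OC(/C=C/c1ccc(OCc2ccccc2)c(OCc2ccccc2)c1)c1ccc(OCc2ccccc2)c(OCc2ccccc2)c1O
F3 | step 7 | (2S)-7,8-bis(benzyloxy)-2-[3,4-bis(benzyloxy)phenyl]-2H-chromene | C(c1ccccc1)Oc1ccc([C@H]2Oc3c(ccc(OCc4ccccc4)c3OCc3ccccc3)C=C2)cc1OCc1ccccc1
F4 | step 7 | (2R,3S,4S)-7,8-bis(benzyloxy)-2-[3,4-bis(benzyloxy)phenyl]chroman-3,4-diol (2,3-trans-3,4-cis) | C(c1ccccc1)Oc1ccc([C@H]2Oc3c(ccc(OCc4ccccc4)c3OCc3ccccc3)[C@H](O)[C@@H]2O)cc1OCc1ccccc1
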